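## Structural features

The target is a single 27-membered macrolactone built from 26 carbons and one ring oxygen, with the carbonyl as C1, the oxygen-bearing methylene as C26 and an unbroken polymethylene chain C2–C25 between them. It has no branches, no double bonds and no stereocentres, so no question of neighbouring stereocentres or relative configuration arises. The only reactive group is the ester, which tolerates neutral metathesis catalysts and catalytic hydrogenation but is at risk from hydroxide, alkoxides, hydride donors and strong acid. The real difficulty is ring formation, because closure of a 27-membered ring competes with oligomerisation, and the carbon count must be exact since a lactone one or two CH2 groups too large or too small could hardly be separated from a molecule whose only polar handle is the ester. The featureless chain is also the opportunity: a C=C placed anywhere between C2 and C25 disappears on hydrogenation, so the ring-forming bonds may be chosen freely. The key step uses this at C9=C10 and C19=C20: the atoms C1–C9 and C20–C26 with the ring oxygen are exactly the 16-carbon unsaturated lactone 1, whose alkene joins C9 to the carbon that becomes C20, and the ten carbons C10–C19 are exactly the ring of 2.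

## Logic of the disconnections

From 4 to 3: no skeletal bond is cut. Two hydrogen pairs are removed in the retrosynthetic sense, at C9/C10 and at C19/C20, which turns the saturated ring of 4 into the diene 3. The reason is to create two metathesis retrons in an otherwise inert chain, at positions that match available rings. The gain is that 3 can be taken apart at two double bonds at once. The demand on the forward step is modest: two isolated disubstituted alkenes of either geometry must be saturated without touching the lactone, and the E/Z heterogeneity of 3 then no longer matters.

From 3 to 1 and 2: both C9=C10 and C19=C20 are cut together and the four alkylidene ends are re-paired, C9 with C20 to give the alkene of 1 and C10 with C19 to give the alkene of 2. The cut is made there because each fragment is then a ring with one alkene, the ester is already in place in 1, and no open-chain intermediate or lactonisation is needed. The gain is large: the 27-membered ring falls to a 17-membered and a 10-membered ring, both used as bought, and every atom of both ends up in 3. The demand on the forward step is heavy: exactly one unit of 2 must be inserted into one molecule of 1, although the two alkenes have no intrinsic chemical difference. Control must come from the residual strain of 2, an excess of 1, slow feeding of 2 and high dilution, and double-bond migration must be suppressed so that the ring size stays exact.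

## Other disconnections considered

Alternative 1: The cut is the C11–C12 single bond between the two alkynes of hexacosa-10,12-diyn-26-olide A1. It leads back to the open-chain diyne ester pentadec-14-yn-1-yl undec-10-ynoate A2, and from there to undec-10-ynoic acid A3 and pentadec-14-yn-1-ol A4.
- Forward key step: A2 would be added slowly to Cu(OAc)2 in warm pyridine (Eglinton coupling). Divalent copper oxidises the two acetylide ends and joins C11 to C12. Exhaustive hydrogenation of A1 over Pd/C would then give 4.
- In its favour: the coupling is irreversible, and the ring size is written into A2, so no ring of a neighbouring size can arise. The only by-products to expect are cyclic dimers and higher oligomers of at least twice the mass. The 1,3-diyne rod fits a 27-membered ring without strain, and the ester is indifferent to Cu(OAc)2 in pyridine.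
- Against it: A4 is not a stock chemical and would need about three steps of its own (chain assembly and a terminal-alkyne isomerisation, for instance). With esterification, closure and hydrogenation the sequence would run to about six steps. It also needs an excess of the copper salt, large volumes of pyridine and uptake of four equivalents of H2.
- Comparison: on control of product identity this plan is the better one, because closure is unimolecular and kinetically controlled, whereas step 1 rests on a statistical ring-chain equilibrium. On structure the two are equal: both put removable unsaturation into the C2–C25 chain and both finish with the same hydrogenation. On step economy and atom economy the chosen plan is ahead (two steps from two catalogue compounds, no stoichiometric metal).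

Alternative 2: The cut is the C13=C14 double bond of hexacos-13-en-26-olide A5 (E/Z mixture). It leads back to erucyl erucate A6, that is (Z)-docos-13-en-1-yl (Z)-docos-13-enoate.
- Forward key step: a catalyst such as RuCl2(=CHPh)(H2IMes)(PCy3) would exchange the two internal cis alkenes of A6 at high dilution. C13 of the acyl chain joins C13 of the alkyl chain (C14 of the lactone), and octadec-9-ene A7 is released. Hydrogenation of A5 would give 4.
- In its favour: one substrate from a bulk fatty feedstock, closure by the best-precedented reaction type for large lactones (ring-closing metathesis of a diene ester), and a two-step count. The by-products are easy to tell apart: A7 is a hydrocarbon, and cyclic oligomers differ from A5 by a full 26 carbons.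
- Against it: 18 of the 44 carbons of A6 are discarded. A7 is not volatile, stays in solution and can re-open A5, so only dilution drives the closure. Internal alkenes react more sluggishly than terminal ones. Technical grades of A6 carry shorter monoene homologues that would lead to lactones two or four carbons smaller, so a pure sample of A6 would first have to be prepared, which adds steps.
- Comparison: on step count this plan is the equal of the chosen one, and on precedent and ease of separating oligomers it is the better. Both share the same catalyst, the same reversible [2+2] manifold, the same sensitivity to double-bond migration and the same final hydrogenation. The chosen plan is ahead on atom economy (every carbon of both partners ends up in 3) and on the defined purity of its starting materials.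

Alternative 3: The cut is the C16=C17 double bond of hexacos-16-en-26-olide A8 (E/Z mixture). It is traced back to a sulfonyl bridge between C16 and C17 in the 28-membered sulfone lactone 1-oxa-12-thiacyclooctacosan-28-one 12,12-dioxide A9. A9 would come by oxidation of the sulfide lactone 1-oxa-12-thiacyclooctacosan-28-one A10, and A10 from 16-sulfanylhexadecanoic acid A11 and 10-bromodecan-1-ol A12 by S-alkylation and macrolactonisation.
- Forward key step: KOH on alumina with CBr2F2 would halogenate the sulfone at an α-carbon. 1,3-Elimination would give the episulfone, which loses sulfur dioxide A13 to form C16=C17 and contract the ring by one atom (Ramberg–Bäcklund reaction). Hydrogenation of A8 would give 4.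
- In its favour: the ring size is fixed by the substrate, the extrusion is irreversible, and the 28-membered ring can be closed by a reliable C–O or C–S bond formation.
- Against it: ring contraction is not ring formation. A macrocyclisation of the same difficulty is still needed, so the sulfur detour adds oxidation, contraction and hydrogenation to a ring closure that an all-carbon chain could have undergone directly at the ester oxygen. The lactone is exposed to hydroxide, and its own C2 methylene could be deprotonated and halogenated under the same conditions. CBr2F2 is an ozone-depleting, regulated reagent.
- Comparison: on control of ring size this plan is the better one, and on the final hydrogenation it is equal. On functional-group tolerance it is weaker (strong base against a neutral alkylidene catalyst), and on step economy much weaker (about five steps against two).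

Key step: step 1

Remark 1: compounds 1 and 2 are taken as catalogue chemicals; 1 is sold E-rich, and any Z isomer in it is equally usable because alkene geometry is scrambled in step 1 and removed in step 2.

Remark 2: the atom counts of all structures agree (16 + 10 = 26 carbons; C16H28O2 + C10H18 = C26H46O2), so no structure needs correcting. The precursors are used in a refined way: 2 retains some medium-ring strain and is the limiting, slowly fed partner, 1 is charged in threefold molar excess as a recoverable reservoir, and an isomerisation suppressor is added.

Remark 3: ruthenium-bound alkylidenes and ruthenacyclobutanes are states of the catalyst, not compounds of the route, and carry no numbers. The overall equation of step 1 is one molecule of 1 plus one molecule of 2 giving 3 with every atom retained, and that of step 2 is the addition of two molecules of H2 to 3.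

## Route

Step 1
Reactants: 1 (E)-oxacycloheptadec-10-en-2-one [(9E)-hexadec-9-en-16-olide]; 2 (Z)-cyclodecene
Product: 3 hexacosa-9,19-dien-26-olide (E/Z mixture at both alkenes)
Conditions: RuCl2(=CHPh)(H2IMes)(PCy3) (second-generation Grubbs catalyst, 5 mol% relative to 2), 1,4-benzoquinone (10 mol%), degassed CH2Cl2 (5 mM in 1, threefold excess of 1 over 2), 40 °C, 2 added by syringe pump over 12 h, then 4 h; ethyl vinyl ether quench; bulb-to-bulb distillation of excess 1, then AgNO3-impregnated silica gel
Reagents that add atoms: none
Why: Proposed new method: the closest known reaction type is ring-expansion metathesis of a cycloalkene with an acyclic diene (ring-opening cross metathesis followed by ring-closing metathesis), and the back-biting of ring-opening metathesis polymers to cyclic oligomers shows that a ring can also serve as the diene partner; what has not been shown is the crossed one-to-one version between a medium-ring cycloalkene and a macrocyclic unsaturated lactone. The alkylidene derived from RuCl2(=CHPh)(H2IMes)(PCy3) should add to the alkene of 2 in a [2+2] cycloaddition, the ruthenacyclobutane should open by cycloreversion to a ten-carbon chain-end alkylidene, this should add across C9=C10 of 1 in the same way, and the new chain end should then back-bite onto the distal alkene of the combined chain. This last event closes the 27-membered ring by intramolecular alkene metathesis (macrocyclic ring-closing metathesis under ring-chain equilibrium), so that C9=C10 and C19=C20 are both new double bonds and the alkylidene is released to carry on. Compound 2 retains some medium-ring strain, so at millimolar concentration its opening should be practically one-way, whereas strain-free 1 is re-formed again and again by back-biting and so acts as a reservoir. The selectivity needed is insertion of exactly one unit of 2 into one molecule of 1, against the 20-membered cyclodimer of 2, double insertion, dimers of 1 and polymer: the excess of 1 and the slow feed of 2 make a chain end that carries a freshly opened unit of 2 meet 1 far more often than 2, high dilution makes back-biting faster than chain growth, and the by-products differ from 3 by ten or sixteen carbons and in their number of alkenes, so that distillation and chromatography on AgNO3-impregnated silica gel should resolve them. Added 1,4-benzoquinone should suppress hydride-mediated double-bond migration, which would otherwise be followed by metathesis to rings one carbon larger or smaller that could not be removed after step 2. The ester is inert to the alkylidene, no stereocentre is formed, and the E/Z mixture at both alkenes is irrelevant because both are saturated in step 2.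

Step 2
Reactants: 3 hexacosa-9,19-dien-26-olide (E/Z mixture)
Product: 4 oxacycloheptacosan-2-one (26-hexacosanolide)
Conditions: H2 (1 atm), 10% Pd/C (palladium on carbon), EtOAc, rt; filtration through Celite, recrystallisation
Reagents that add atoms: none
Why: Heterogeneous catalytic hydrogenation of two isolated disubstituted alkenes; all E/Z isomers of 3 converge on the same saturated ring, the lactone is inert in a non-nucleophilic solvent, and no stereocentre arises.

## Compound list

1 | (E)-oxacycloheptadec-10-en-2-one [(9E)-hexadec-9-en-16-olide] | O=C1CCCCCCC/C=C/CCCCCCO1 | starting material
2 | (Z)-cyclodecene (cis-cyclodecene) | C1CCCC/C=C\CCC1 | starting material
3 | hexacosa-9,19-dien-26-olide (oxacycloheptacosa-10,20-dien-2-one), E/Z mixture at both alkenes, geometry not defined | O=C1CCCCCCCC=CCCCCCCCCC=CCCCCCCO1 | intermediate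
4 | oxacycloheptacosan-2-one (26-hexacosanolide) | O=C1CCCCCCCCCCCCCCCCCCCCCCCCCO1 | target

## Step count and least certain steps

Total step count: 2. Longest linear sequence: 2 steps (1 or 2 to 4). The route has only two steps, so both are assessed, the labelled step first.

Step 1 (key step, new method). What may go wrong is statistical scrambling under ring-chain equilibrium: self-insertion of 2 (20-membered cyclodimer, polymer), a second insertion into 3 (which has two alkenes and is re-opened more readily than 1) and dimerisation of 1 could leave 3 as a minor component, because the two alkenes have no intrinsic chemical difference and the outcome rests only on strain, stoichiometry and dilution. Further risks are double-bond migration before metathesis, which would shift the ring size by single carbons, and decay of the catalyst during a long, very dilute addition. The fallback uses known chemistry, sets out from 1 and returns to the route at 4; it replaces the ring insertion by chain extension and classical macrolactonisation. Partial reduction of 1 with iBu2AlH in CH2Cl2 at −78 °C should open the ring to (E)-16-hydroxyhexadec-9-enal F1. Heating commercial 10-bromodecanoic acid with PPh3 in MeCN gives (9-carboxynonyl)triphenylphosphonium bromide F2, which is converted with NaN(SiMe3)2 in THF into the carboxylate ylide; a Wittig reaction with F1 (excess ylide, free hydroxyl tolerated) should give (10Z,19E)-26-hydroxyhexacosa-10,19-dienoic acid F3, with all 26 carbons in one chain. Yamaguchi macrolactonisation (2,4,6-trichlorobenzoyl chloride, Et3N, THF; then slow addition to DMAP in toluene at reflux under high dilution) should close (10Z,19E)-hexacosa-10,19-dien-26-olide F4, a positional isomer of 3, and hydrogenation of F4 under the conditions of step 2 gives 4. Here the ring size is fixed by the seco-acid, at the cost of four operations.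

Step 2. What may go wrong is incomplete saturation: ruthenium, phosphine or quinone residues carried over from step 1 may poison the palladium surface, and the waxy substrate and product may dissolve poorly at room temperature, while traces of monoene would be very hard to remove from 4. The fallback sets out from 3 and returns at 4 without any new compound: a metal-free diimide reduction, with diimide generated in situ from p-toluenesulfonyl hydrazide and NaOAc in refluxing THF/water, transfers H2 to each alkene in a concerted syn fashion, is insensitive to catalyst poisons and leaves the lactone untouched.

## Further compounds

F1 | step 1 | (E)-16-hydroxyhexadec-9-enal | O=CCCCCCCC/C=C/CCCCCCO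
F2 | step 1 | (9-carboxynonyl)triphenylphosphonium bromide | OC(=O)CCCCCCCCC[P+](c1ccccc1)(c1ccccc1)c1ccccc1.[Br-]
F3 | step 1 | (10Z,19E)-26-hydroxyhexacosa-10,19-dienoic acid | OC(=O)CCCCCCCC/C=C\CCCCCCC/C=C/CCCCCCO
F4 | step 1 | (10Z,19E)-hexacosa-10,19-dien-26-olide [(11Z,20E)-oxacycloheptacosa-11,20-dien-2-one] | O=C1CCCCCCCC/C=C\CCCCCCC/C=C/CCCCCCO1
F0 | step 2 | none | none
A1 | alternative 1 | hexacosa-10,12-diyn-26-olide | O=C1CCCCCCCCC#CC#CCCCCCCCCCCCCCO1
A2 | alternative 1 | pentadec-14-yn-1-yl undec-10-ynoate | C#CCCCCCCCCC(=O)OCCCCCCCCCCCCCC#C
A3 | alternative 1 | undec-10-ynoic acid | OC(=O)CCCCCCCCC#C
A4 | alternative 1 | pentadec-14-yn-1-ol | OCCCCCCCCCCCCCC#C
A5 | alternative 2 | hexacos-13-en-26-olide (E/Z mixture) | O=C1CCCCCCCCCCCC=CCCCCCCCCCCCCO1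
A6 | alternative 2 | erucyl erucate, (Z)-docos-13-en-1-yl (Z)-docos-13-enoate | CCCCCCCC/C=C\CCCCCCCCCCCC(=O)OCCCCCCCCCCCC/C=C\CCCCCCCC
A7 | alternative 2 | octadec-9-ene (E/Z mixture) | CCCCCCCCC=CCCCCCCCC
A8 | alternative 3 | hexacos-16-en-26-olide (E/Z mixture) | O=C1CCCCCCCCCCCCCCC=CCCCCCCCCCO1
A9 | alternative 3 | 1-oxa-12-thiacyclooctacosan-28-one 12,12-dioxide | O=C1CCCCCCCCCCCCCCCS(=O)(=O)CCCCCCCCCCO1
A10 | alternative 3 | 1-oxa-12-thiacyclooctacosan-28-one | O=C1CCCCCCCCCCCCCCCSCCCCCCCCCCO1
A11 | alternative 3 | 16-sulfanylhexadecanoic acid | OC(=O)CCCCCCCCCCCCCCCS
A12 | alternative 3 | 10-bromodecan-1-ol | OCCCCCCCCCCBr
A13 | alternative 3 | sulfur dioxide | O=S=O
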